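**Assumption:** Vidalol A has no stereocentre (it is achiral), so "the single enantiomer" is the compound itself and no stereocontrol is needed. 5-Bromovanillin and 2-bromo-1,3,5-trimethoxybenzene are taken as commercial.

## Retrosynthetic overview

1. Vidalol A (7) ⇐ global O-demethylation of tetramethyl ether 5, which already carries all three C–Br bonds and the full carbon skeleton.
2. 5 ⇐ Friedel–Crafts benzylation (Ar–CH2 bond) of 2-bromo-1,3,5-trimethoxybenzene (4) with the p-hydroxybenzyl alcohol 3.
3. 3 ⇐ reduction of 5,6-dibromovanillin (2) ⇐ bromination of 5-bromovanillin (1).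
4. No ring is formed: both benzene rings are bought, ring A is elaborated first (steps 1–2), then joined to ring B (step 3).

## Route

Step 1
Reactants: 1 5-bromovanillin (3-bromo-4-hydroxy-5-methoxybenzaldehyde)
Product: 2 5,6-dibromovanillin (2,3-dibromo-4-hydroxy-5-methoxybenzaldehyde)
Conditions: Br2 (1.3 equiv), Fe powder (cat.), AcOH, 25–40 °C
Reagents that add atoms: bromine Br2 (BrBr)
Why: Electrophilic aromatic bromination (FeBr3 formed in situ); both positions ortho and the position para to the OH are occupied, so the OMe group directs the new Br para to itself (C-6 of vanillin numbering), giving the 2,3-dibromo-4,5-dioxygenated pattern of ring A, with no stereocentre formed.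

Step 2
Reactants: 2 5,6-dibromovanillin
Product: 3 2,3-dibromo-4-(hydroxymethyl)-6-methoxyphenol (2,3-dibromo-4-hydroxy-5-methoxybenzyl alcohol)
Conditions: NaBH4 (1.5 equiv), THF–MeOH (4:1), 0 °C to rt; near-neutral aqueous work-up (pH 6–7)
Reagents that add atoms: none
Why: Chemoselective borohydride reduction of the aldehyde to the primary alcohol; aryl bromides, phenol and methyl ether are inert, and the near-neutral work-up keeps the acid-labile p-hydroxybenzyl alcohol from self-etherifying.

Step 3
Reactants: 3 2,3-dibromo-4-(hydroxymethyl)-6-methoxyphenol; 4 2-bromo-1,3,5-trimethoxybenzene (3 equiv, excess recovered)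
Product: 5 2,3-dibromo-4-[(3-bromo-2,4,6-trimethoxyphenyl)methyl]-6-methoxyphenol
Conditions: TsOH·H2O (5 mol %), HFIP, rt
Reagents that add atoms: none
Why: Acid-catalysed Friedel–Crafts benzylation: the alcohol ionises easily to a para-hydroxy-stabilised benzylic cation, which the electron-rich arene 4 captures at one of its two equivalent free positions (each ortho, ortho and para to OMe), while the excess of 4 suppresses a second benzylation; no stereocentre is formed.

Step 4
Reactants: 5 2,3-dibromo-4-[(3-bromo-2,4,6-trimethoxyphenyl)methyl]-6-methoxyphenol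
Product: 7 vidalol A (2-bromo-4-[(2,3-dibromo-4,5-dihydroxyphenyl)methyl]benzene-1,3,5-triol), via borate ester 6 (not isolated)
Conditions: BBr3 (10 equiv), CH2Cl2, −78 °C to rt; then ice–water
Reagents that add atoms: none
Why: BBr3 ether cleavage (Lewis acid complexation, then SN2 attack of bromide on each O-methyl) converts all four aryl methyl ethers into boron-bound phenoxides 6 that hydrolyse on work-up, while the aryl C–Br bonds and the diarylmethane are left intact at or below room temperature; the product is achiral.

## Compound list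

1 | 5-bromovanillin (3-bromo-4-hydroxy-5-methoxybenzaldehyde) | COc1cc(C=O)cc(Br)c1O | starting material
2 | 5,6-dibromovanillin (2,3-dibromo-4-hydroxy-5-methoxybenzaldehyde) | COc1cc(C=O)c(Br)c(Br)c1O | intermediate
3 | 2,3-dibromo-4-(hydroxymethyl)-6-methoxyphenol | COc1cc(CO)c(Br)c(Br)c1O | intermediate
4 | 2-bromo-1,3,5-trimethoxybenzene | COc1cc(OC)c(Br)c(OC)c1 | starting material
5 | 2,3-dibromo-4-[(3-bromo-2,4,6-trimethoxyphenyl)methyl]-6-methoxyphenol | COc1cc(Cc2c(OC)cc(OC)c(Br)c2OC)c(Br)c(Br)c1O | intermediate
6 | 2,6,7-tribromo-5-{[3-bromo-2,4,6-tris(dibromoboryloxy)phenyl]methyl}-1,3,2-benzodioxaborole (idealised formula of the boron-bound pentaphenoxide; cyclic B–Br catechol borate on ring A, three O–BBr2 groups on ring B) | BrB1Oc2cc(Cc3c(OB(Br)Br)cc(OB(Br)Br)c(Br)c3OB(Br)Br)c(Br)c(Br)c2O1 | intermediate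
7 | vidalol A (2-bromo-4-[(2,3-dibromo-4,5-dihydroxyphenyl)methyl]benzene-1,3,5-triol; no stereocentre) | Oc1cc(Cc2c(O)cc(O)c(Br)c2O)c(Br)c(Br)c1O | target

## Summary

Total step count: 4.
Longest linear sequence: 4 steps (1 → 2 → 3 → 5 → 7; compound 4 is bought and enters in step 3).

## Steps most likely to fail, with fallbacks

**Step 4 (global demethylation).** The three flanked ring-B methyl ethers may need forcing, and HBr/BBr3 could then cleave the electron-rich Ar–CH2 bond (retro-Friedel–Crafts) or shift bromine on the phloroglucinol ring. The fallback removes every methyl group before the C–C bond exists and then joins the two free polyphenols; it sets out from 2 and 4 and comes back to the route at 7. BBr3 (CH2Cl2, −78 to 0 °C) cleaves the single guaiacol ether of 2 by way of 2,6,7-tribromo-1,3,2-benzodioxaborole-5-carbaldehyde F1, which on aqueous work-up gives 2,3-dibromo-4,5-dihydroxybenzaldehyde F2. NaBH4 in THF–MeOH reduces this to lanosol F3 (2,3-dibromo-4,5-dihydroxybenzyl alcohol). Separately, 4 with BBr3 passes through 2-bromo-1,3,5-tris(dibromoboryloxy)benzene F4 to 2-bromobenzene-1,3,5-triol F5. Lanosol F3 is then added slowly to F5 (4 equiv) with 5 mol % TsOH in HFIP or aqueous dioxane at 25–40 °C. This C-benzylates F5 at one of its two equivalent free positions and gives 7 directly; the excess of F5 suppresses the bis-benzyl product.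

**Step 3 (Friedel–Crafts benzylation).** Compound 4 is a weaker nucleophile than its bromine-free parent, the product can be benzylated a second time, and under acid the bromoarene can pass on Br+. The fallback makes the C–C bond with the bromine-free arene and brominates afterwards; it sets out from 3 and comes back at 5. Compound 3 and commercial 1,3,5-trimethoxybenzene (COc1cc(OC)cc(OC)c1, 5 equiv) under the same TsOH/HFIP conditions give 2,3-dibromo-6-methoxy-4-[(2,4,6-trimethoxyphenyl)methyl]phenol F6. NBS (1.0 equiv, MeCN, 0 °C) then brominates one of the two equivalent, strongly activated C–H positions of the trimethoxyphenyl ring to give 5. Ring A is far less reactive because it carries two bromines and has no free position ortho or para to its OH.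

**Step 1 (second bromination).** The ring is deactivated and still carries a free hydroxyl para to the formyl group, so the risks are low conversion and ipso attack at C-1 (bromodeformylation). The fallback leaves the free-phenol series altogether; it sets out from 1 and comes back at 6. O-Methylation (MeI, K2CO3, DMF) gives 3-bromo-4,5-dimethoxybenzaldehyde F7, in which no OH can steer bromine to the formyl-bearing carbon. Br2/Fe/AcOH brominates para to the 5-OMe to give 2,3-dibromo-4,5-dimethoxybenzaldehyde F8, and NaBH4 gives (2,3-dibromo-4,5-dimethoxyphenyl)methanol F9. Because this non-phenolic alcohol ionises less easily, stoichiometric AlCl3 (1.2 equiv, CH2Cl2, 0 °C) is used to benzylate 4, giving 2-bromo-4-[(2,3-dibromo-4,5-dimethoxyphenyl)methyl]-1,3,5-trimethoxybenzene F10. BBr3 converts F10 into the same borate ester 6, which is hydrolysed to 7 as in step 4.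

## Further compounds

F1 | step 4 | 2,6,7-tribromo-1,3,2-benzodioxaborole-5-carbaldehyde | O=Cc1cc2OB(Br)Oc2c(Br)c1Br
F2 | step 4 | 2,3-dibromo-4,5-dihydroxybenzaldehyde | O=Cc1cc(O)c(O)c(Br)c1Br
F3 | step 4 | lanosol (2,3-dibromo-4,5-dihydroxybenzyl alcohol) | OCc1cc(O)c(O)c(Br)c1Br
F4 | step 4 | 2-bromo-1,3,5-tris(dibromoboryloxy)benzene | BrB(Br)Oc1cc(OB(Br)Br)c(Br)c(OB(Br)Br)c1
F5 | step 4 | 2-bromobenzene-1,3,5-triol | Oc1cc(O)c(Br)c(O)c1
F6 | step 3 | 2,3-dibromo-6-methoxy-4-[(2,4,6-trimethoxyphenyl)methyl]phenol | COc1cc(Cc2c(OC)cc(OC)cc2OC)c(Br)c(Br)c1O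
F7 | step 1 | 3-bromo-4,5-dimethoxybenzaldehyde | COc1cc(C=O)cc(Br)c1OC
F8 | step 1 | 2,3-dibromo-4,5-dimethoxybenzaldehyde | COc1cc(C=O)c(Br)c(Br)c1OC
F9 | step 1 | (2,3-dibromo-4,5-dimethoxyphenyl)methanol | COc1cc(CO)c(Br)c(Br)c1OC
F10 | step 1 | 2-bromo-4-[(2,3-dibromo-4,5-dimethoxyphenyl)methyl]-1,3,5-trimethoxybenzene | COc1cc(Cc2c(OC)cc(OC)c(Br)c2OC)c(Br)c(Br)c1OC
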